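(The numbers in the tables come from a simulation from invented constants; the scatter is artificial.)

Put the rungs of this flask in order of speed, fastest first; I did that before reckoning anything.

| flask | G | X | remark | time |
|---|---|---|---|---|
| north | 0.42 M | 0.21 M | run made earlier |  |
| south-west | 0.66 M | 0.21 M | run made earlier |  |
| north-east | 0.30 M | 0.32 M | run made earlier |  |
| flask | 0.30 M | 0.210 M |  | 10 min |

- north (time / min: Q / %, G / %): 0.167: 30.6, 66.7; 0.250: 35.1, 63.6; 0.667: 35.7, 61.9; 1.50: 31.6, 63.9; 4.00: 26.6, 68.3; 10.0: 19.0, 72.7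
- south-west (time / min: Q / %, G / %): 0.167: 25.1, 72.7; 0.250: 25.8, 72.4; 0.667: 23.9, 75.0; 1.50: 23.0, 73.8; 4.00: 24.0, 76.4; 10.0: 17.8, 79.0
- north-east (time / min: Q / %, G / %): 0.167: 50.0, 48.6; 0.333: 54.2, 39.9; 1.00: 44.2, 45.4; 3.00: 30.6, 54.6; 10.0: 24.8, 60.3

(each reading ± 1 percentage point)

* time, not beyond 10 min, at which the flask holds most Q
* the amount of Q, in percent of the G charged, at that time
* the first time at which Q reaches 31 %, in the same percent, in min

- candidate steps: G + X <-> D + Q; Q + X <-> D + J; J + X <-> D + Z; Z + X <-> D + L; X -> E

1. First rung: in the north run, G + X <-> D + Q carried Q to a top reading of 35.7 % by 0.667 min.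
2. Small rung: at that reading G and Q together left 2.40 % of the G charged. I treated the later exchanges as a correction and let them sit inside one number.
3. That number is the peak quotient, an apparent equilibrium constant: c_D c_Q/(c_G c_X) at the top of Q, with c_D = c_Q and with c_G and c_X each the charge less c_Q. The north run gave 1.39, the south-west run 1.49 and the north-east run 1.22.
4. Last rung: the north run's Q then fell to 19.0 % by 10.0 min, a fall that took longer than the climb.
5. My reckoning: the north quotient with the flask's charges gave a top of Q at 44.4 %.
6. The forecast, made on its own grounds, said 44.5 % (from 41 % to 48 %) at 0.4 min, with 31 % first reached at 0.11 min, and added: “Q then declines slowly as X is lost”. Its figure for the top stood close to mine.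

The flask gave 44.0 % at 0.436 min, and reached 31 % at 0.108 min.

    G + X ⇌ D + Q (K = 2.70, k = 0.410 M⁻¹ s⁻¹)
    Q + X ⇌ D + J (K = 0.540, k = 0.0530 M⁻¹ s⁻¹)
    J + X ⇌ D + Z (K = 10.0, k = 0.240 M⁻¹ s⁻¹)
    Z + X ⇌ D + L (K = 32.0, k = 1.20 M⁻¹ s⁻¹)
    X → E (k = 0.00190 s⁻¹)

The flask's top lay 0.40 percentage points under the figure from the peak quotient 1.39. At the start, the forward first exchange used X at 65 times the rate of the path from X to E. The half-life of G by that forward path as charged, 0.13 min, was shorter than the 6.1 min half-life of X by the path to E at the longest time. With 0.13 M of X, the same quotient gave the neighbour flask 32.3 %, and that flask's top stood at 32.5 %.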